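**Retrosynthetic overview**

- Labels: the dihydrobenzofuran with the Z-styryl group is O1/C2/C3/C3a–C7a (benzo ring = ring A, styryl at C4). The second dihydrobenzofuran is primed (benzo ring = ring B) and is bonded through C5' to C3.
- Feature: the route rests on the O1'–C2'–C3'–H unit. C2' carries a para-oxygenated phenyl group that can hold positive charge. C3' carries only H besides its two aryl groups. This heterocycle is therefore what forms when a proton goes to C3' and the ring B phenol oxygen goes to C2' of a 1,1,2-triarylethene.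
- Disconnections: Z-alkene from the C4 alkyne (last step); seven OH from OMe; O1–C2 and C2–C3 from a [4+1] annulation of a ring A ortho-quinone methide (exocyclic C3) with a chiral 4-methoxybenzyl sulfonium ylide; C3–C5' from a C5' aryllithium and a ring A salicylaldehyde; O1'–C2' and C3'–H from asymmetric protonation–cyclisation of triarylethene 9.
- Ring order: the ring B heterocycle first (step 5), the ring A heterocycle second (step 13).

Key step: step 5

Assumption: precedent does not fix the sense of induction of either chiral reagent, so a first run settles the choice of IDPi enantiomer (step 5), while the (1R,4R,5R)-sulfide from (R)-limonene (steps 9, 10, 13) is written as the antipode that gives the drawn configurations; if its first run shows the opposite sense, the sulfide from (S)-limonene is used and nothing else changes.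

**Route**

Step 1
Reactants: 1 5-bromo-2-hydroxy-3-methoxybenzaldehyde; 2 1-bromo-3,5-dimethoxybenzene
Product: 4 4-bromo-2-[(3,5-dimethoxyphenyl)(hydroxy)methyl]-6-methoxyphenol (racemic), via 3,5-dimethoxyphenylmagnesium bromide 3 (not isolated)
Conditions: 2, Mg, THF, reflux; then 1 (0.45 equiv), THF, 0 °C → rt; then H2O
Reagents that add atoms: none
Why: Grignard addition to an aldehyde, in which the first equivalent of 3 only deprotonates the phenol, the second adds to the formyl group, the aryl bromide of 1 is inert to an arylmagnesium halide without a catalyst, and the racemic carbinol centre is erased in step 2.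

Step 2
Reactants: 4 4-bromo-2-[(3,5-dimethoxyphenyl)(hydroxy)methyl]-6-methoxyphenol
Product: 5 (5-bromo-2-hydroxy-3-methoxyphenyl)(3,5-dimethoxyphenyl)methanone
Conditions: activated MnO2 (excess), CH2Cl2, rt
Reagents that add atoms: none
Why: Benzylic alcohol oxidation with MnO2 under neutral conditions; phenol coupling is held back because both ortho positions and the para position of the phenol are substituted, and the product is stabilised by its O–H···O=C hydrogen bond.

Step 3
Reactants: 5 (5-bromo-2-hydroxy-3-methoxyphenyl)(3,5-dimethoxyphenyl)methanone; 6 4-methoxybenzyl chloride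
Product: 8 4-bromo-2-[1-(3,5-dimethoxyphenyl)-1-hydroxy-2-(4-methoxyphenyl)ethyl]-6-methoxyphenol (racemic), via 4-methoxybenzylmagnesium chloride 7 (not isolated)
Conditions: 6, Mg, THF, 0 °C (slow addition); then 5 (0.33 equiv), 0 °C → rt; then H2O
Reagents that add atoms: none
Why: Grignard addition to a non-enolisable diaryl ketone, the standard entry to 2-(1-arylvinyl)phenols; one equivalent of 7 is spent on the phenol, the excess adds to the magnesium-chelated carbonyl, and the racemic tertiary centre disappears in step 4.

Step 4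
Reactants: 8 4-bromo-2-[1-(3,5-dimethoxyphenyl)-1-hydroxy-2-(4-methoxyphenyl)ethyl]-6-methoxyphenol
Product: 9 4-bromo-2-[1-(3,5-dimethoxyphenyl)-2-(4-methoxyphenyl)ethenyl]-6-methoxyphenol (E/Z mixture, Z isomer drawn)
Conditions: PPTS (10 mol %), 4 Å MS, toluene, 60 °C
Reagents that add atoms: none
Why: Acid-catalysed E1 dehydration, in which the tertiary, doubly benzylic, ortho-hydroxy carbinol ionises with an acid as weak as PPTS and loses a benzylic proton, while that acid is far too weak to protonate the product at C3', so no racemic ring closure should precede step 5.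

Step 5
Reactants: 9 4-bromo-2-[1-(3,5-dimethoxyphenyl)-2-(4-methoxyphenyl)ethenyl]-6-methoxyphenol
Product: 10 (2R,3R)-5-bromo-3-(3,5-dimethoxyphenyl)-7-methoxy-2-(4-methoxyphenyl)-2,3-dihydro-1-benzofuran (trans; C2 and C3 of this name are C2' and C3')
Conditions: IDPi (5 mol %, whichever enantiomer leads to (2R,3R)-10; two homochiral 3,3'-bis[3,5-bis(trifluoromethyl)phenyl]-BINOL units on a P–N–P core, both phosphorus atoms as P=N–SO2CF3), 5 Å MS, toluene (0.02 M), −20 °C → 0 °C, under argon
Reagents that add atoms: none
Why: Proposed new method: the IDPi, which is acidic enough to protonate styrenes, hands its proton to C3' of 9 inside the chiral ion pair, which creates the C3' stereocentre and a 4-methoxybenzyl cation at C2' that the neighbouring phenol oxygen O1' captures. The closest known reactions are IDPi-catalysed asymmetric intramolecular hydroalkoxylations of alkenols and chiral phosphoric acid reactions of ortho-hydroxystyrenes; the new element is that the proton, not the C–O bond, writes the primary stereocentre. The single ring closed is formally 5-endo-trig, but it runs as capture of a free, planar benzylic cation whose empty orbital lies within reach of O1', so the geometric objection to 5-endo closure does not apply. C3' is controlled by the confined anion, which must tell the two alkene faces apart at the moment of proton transfer (E and Z forms of 9 equilibrate through the other cation, so alkene geometry is no input), and C2' is controlled by C3', since O1' closes on the rotamer that holds the anisyl group anti to the 3,5-dimethoxyphenyl group. The selectivity needed is regioselective productive protonation: a proton placed on C2' gives a quinone-methide-like cation at C3' that has no nucleophile able to form a viable ring and can only give the proton back, while high dilution keeps the electron-rich aryl rings of a second molecule away from the C2' cation. Because 10 can re-ionise at C2' and that cation can also shed the C3' proton, the run is held at the lowest temperature that still turns over and is stopped at full conversion, so that the trans relation is kinetic and the C3' configuration is not washed out.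

Step 6
Reactants: 2 1-bromo-3,5-dimethoxybenzene
Product: 11 2-bromo-4,6-dimethoxybenzaldehyde
Conditions: POCl3, DMF, 0 °C → 90 °C; then H2O (ice)
Reagents that add atoms: N,N-dimethylformamide CN(C)C=O; water O
Why: Vilsmeier–Haack formylation, in which the chloroiminium ion attacks the position para to one methoxy group and ortho to the other in preference to the crowded site between both methoxy groups, and hydrolysis of the aryl iminium salt gives the aldehyde.

Step 7
Reactants: 11 2-bromo-4,6-dimethoxybenzaldehyde
Product: 12 2-bromo-6-hydroxy-4-methoxybenzaldehyde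
Conditions: BCl3 (1.2 equiv), CH2Cl2, −78 °C → 0 °C; then H2O
Reagents that add atoms: none
Why: Chelation-directed aryl methyl ether cleavage, in which BCl3 binds the formyl oxygen and the adjacent methoxy oxygen in a six-membered chelate, so only that methyl group leaves as MeCl while the para methoxy group and the aryl bromide stay.

Step 8
Reactants: 12 2-bromo-6-hydroxy-4-methoxybenzaldehyde; 13 4-ethynylanisole
Product: 14 2-hydroxy-4-methoxy-6-[(4-methoxyphenyl)ethynyl]benzaldehyde
Conditions: PdCl2(PPh3)2 (3 mol %), CuI (5 mol %), Et3N, THF, 60 °C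
Reagents that add atoms: none
Why: Sonogashira coupling, in which the ortho formyl group activates the C–Br bond for oxidative addition and the hydrogen-bonded phenol lies meta to the new alkyne and cannot cyclise onto it.

Step 9
Reactants: 15 (R)-limonene
Product: 16 (1R,4R,5R)-4,7,7-trimethyl-6-thiabicyclo[3.2.1]octane (isothiocineole)
Conditions: S8, gamma-terpinene, neat, 110 °C; distillation
Reagents that add atoms: sulfur S1SSSSSSS1
Why: Known one-pot radical sulfuration of limonene, in which sulfur bridges the ring alkene carbon and the isopropenyl carbon and gamma-terpinene supplies the two hydrogens; C1 comes from limonene, C5 is forced by the bridge and C4 is set by hydrogen delivery to the open face.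

Step 10
Reactants: 16 isothiocineole; 6 4-methoxybenzyl chloride
Product: 17 (1R,4R,5R,6R)-6-(4-methoxybenzyl)-4,7,7-trimethyl-6-thiabicyclo[3.2.1]octan-6-ium tetrafluoroborate
Conditions: NaBF4 (1.5 equiv), MeCN, rt
Reagents that add atoms: sodium tetrafluoroborate [Na+].F[B-](F)(F)F
Why: S-alkylation of a sulfide by a reactive benzylic chloride with exchange to a non-nucleophilic anion that blocks the reverse reaction; only the exo lone pair of sulfur, remote from the C2–C4 bridge, is open, so one configuration at sulfur should result.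

Step 11
Reactants: 10 ring B dihydrobenzofuran 5'-bromide; 14 2-hydroxy-4-methoxy-6-[(4-methoxyphenyl)ethynyl]benzaldehyde
Product: 20 2-{[(2R,3R)-3-(3,5-dimethoxyphenyl)-7-methoxy-2-(4-methoxyphenyl)-2,3-dihydro-1-benzofuran-5-yl](hydroxy)methyl}-5-methoxy-3-[(4-methoxyphenyl)ethynyl]phenol (both carbinol epimers), via ring B aryllithium 18 (not isolated), via sodium formylphenoxide 19 (not isolated)
Conditions: 10, n-BuLi (1.05 equiv), THF, −78 °C; 14 (1.3 equiv), NaH, THF, 0 °C in a second flask, then cannulated into 18, −78 °C → −20 °C; then H2O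
Reagents that add atoms: none
Why: Bromine–lithium exchange followed by 1,2-addition to an aldehyde; exchange at −78 °C outruns deprotonation at C3' and directed ortho-lithiation, prior conversion of 14 into its phenoxide saves the valuable aryllithium, and the unselective carbinol centre (future C3) is erased in step 13.

Step 12
Reactants: 20 ortho-hydroxybenzhydrol
Product: 21 2-{[(2R,3R)-3-(3,5-dimethoxyphenyl)-7-methoxy-2-(4-methoxyphenyl)-2,3-dihydro-1-benzofuran-5-yl](4-methylbenzenesulfonyl)methyl}-5-methoxy-3-[(4-methoxyphenyl)ethynyl]phenol (both epimers at the sulfonyl-bearing carbon)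
Conditions: p-TolSO2H (1.5 equiv), CH2Cl2, 0 °C → rt, under argon
Reagents that add atoms: p-toluenesulfinic acid Cc1ccc(S(=O)O)cc1
Why: SN1-type substitution of an ortho-hydroxybenzhydrol by a sulfinic acid, the usual way to storable ortho-quinone methide precursors; the carbinol, flanked by the ortho-OH/para-OMe ring A and the para-alkoxy ring B, ionises under the mild acidity of the reagent itself, which leaves the alkyne and the ring B heterocycle alone.

Step 13
Reactants: 21 sulfone; 17 chiral 4-methoxybenzyl sulfonium tetrafluoroborate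
Product: 24 (2S,3S)-3-[(2R,3R)-3-(3,5-dimethoxyphenyl)-7-methoxy-2-(4-methoxyphenyl)-2,3-dihydro-1-benzofuran-5-yl]-6-methoxy-2-(4-methoxyphenyl)-4-[(4-methoxyphenyl)ethynyl]-2,3-dihydro-1-benzofuran, via ortho-quinone methide 22 (not isolated), via sulfonium benzylide 23 (not isolated)
Conditions: 17 (1.3 equiv), Cs2CO3 (3 equiv), MeCN/CH2Cl2 1:1, −20 °C → rt
Reagents that add atoms: none
Why: Proposed new method: Cs2CO3 expels sulfinate from 21 to give ortho-quinone methide 22 and deprotonates 17 to benzylide 23, whose carbon adds to C3 (the slim alkyne at C4 keeps that carbon accessible, and only this addition restores the aromatic ring A) and whose sulfide is then displaced from C2 by the phenoxide in a 5-exo-tet closure; the [4+1] annulation of ortho-quinone methides with achiral sulfonium ylides is known and trans-selective, and isothiocineole benzylides are known to react through one ylide face with aldehydes and imines, so the new element is the pairing, in which the ylide face fixes C2, the preference for the trans-forming betaine fixes C3 relative to it, and the remote C2'/C3' centres are expected to play no part.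

Step 14
Reactants: 24 heptamethyl ether alkyne
Product: 25 (2S,3S)-3-[(2R,3R)-3-(3,5-dihydroxyphenyl)-7-hydroxy-2-(4-hydroxyphenyl)-2,3-dihydro-1-benzofuran-5-yl]-2-(4-hydroxyphenyl)-4-[(4-hydroxyphenyl)ethynyl]-2,3-dihydro-1-benzofuran-6-ol
Conditions: BBr3 (15 equiv), CH2Cl2, −78 °C → 0 °C; then H2O (ice)
Reagents that add atoms: none
Why: Lewis acid cleavage of aryl methyl ethers with BBr3, which tolerates diarylalkynes that lack an ortho methoxy group; should O1–C2 or O1'–C2' open, re-closure on work-up returns the trans rings because C3 and C3' are untouched, and the arm is kept as the alkyne here because a stilbene would be protonated and then attacked by ring B.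

Step 15
Reactants: 25 heptaphenol alkyne
Product: 26 target CNP0172909.2, (2S,3S,2'R,3'R), Z-alkene
Conditions: H2 (1 atm), Pd/CaCO3 poisoned with Pb(OAc)2, quinoline, EtOAc/MeOH, rt, light excluded, stopped after one equivalent of H2
Reagents that add atoms: none
Why: Lindlar-type semi-hydrogenation, in which syn delivery of H2 to the adsorbed diarylalkyne gives the Z-alkene, lead and quinoline slow further reduction, the benzylic C–O bonds are not hydrogenolysed under these conditions, and no stereocentre is involved.

**Compound list**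

1 | 5-bromo-2-hydroxy-3-methoxybenzaldehyde | O=Cc1cc(Br)cc(OC)c1O | starting material
2 | 1-bromo-3,5-dimethoxybenzene | COc1cc(Br)cc(OC)c1 | starting material
3 | 3,5-dimethoxyphenylmagnesium bromide | COc1cc([Mg]Br)cc(OC)c1 | intermediate
4 | 4-bromo-2-[(3,5-dimethoxyphenyl)(hydroxy)methyl]-6-methoxyphenol (racemic) | COc1cc(cc(OC)c1)C(O)c1cc(Br)cc(OC)c1O | intermediate
5 | (5-bromo-2-hydroxy-3-methoxyphenyl)(3,5-dimethoxyphenyl)methanone | COc1cc(cc(OC)c1)C(=O)c1cc(Br)cc(OC)c1O | intermediate
6 | 4-methoxybenzyl chloride | COc1ccc(CCl)cc1 | starting material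
7 | 4-methoxybenzylmagnesium chloride | COc1ccc(C[Mg]Cl)cc1 | intermediate
8 | 4-bromo-2-[1-(3,5-dimethoxyphenyl)-1-hydroxy-2-(4-methoxyphenyl)ethyl]-6-methoxyphenol (racemic) | COc1ccc(CC(O)(c2cc(OC)cc(OC)c2)c2cc(Br)cc(OC)c2O)cc1 | intermediate
9 | 4-bromo-2-[1-(3,5-dimethoxyphenyl)-2-(4-methoxyphenyl)ethenyl]-6-methoxyphenol (E/Z mixture, Z drawn) | COc1ccc(/C=C(/c2cc(OC)cc(OC)c2)c2cc(Br)cc(OC)c2O)cc1 | intermediate
10 | (2R,3R)-5-bromo-3-(3,5-dimethoxyphenyl)-7-methoxy-2-(4-methoxyphenyl)-2,3-dihydro-1-benzofuran | Brc1cc(OC)c2c(c1)[C@@H](c1cc(OC)cc(OC)c1)[C@H](c1ccc(OC)cc1)O2 | intermediate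
11 | 2-bromo-4,6-dimethoxybenzaldehyde | COc1cc(Br)c(C=O)c(OC)c1 | intermediate
12 | 2-bromo-6-hydroxy-4-methoxybenzaldehyde | COc1cc(O)c(C=O)c(Br)c1 | intermediate
13 | 4-ethynylanisole | C#Cc1ccc(OC)cc1 | starting material
14 | 2-hydroxy-4-methoxy-6-[(4-methoxyphenyl)ethynyl]benzaldehyde | COc1ccc(C#Cc2cc(OC)cc(O)c2C=O)cc1 | intermediate
15 | (R)-limonene | CC1=CC[C@@H](CC1)C(C)=C | starting material
16 | (1R,4R,5R)-4,7,7-trimethyl-6-thiabicyclo[3.2.1]octane (isothiocineole) | C[C@@H]1CC[C@@H]2C[C@H]1SC2(C)C | intermediate
17 | (1R,4R,5R,6R)-6-(4-methoxybenzyl)-4,7,7-trimethyl-6-thiabicyclo[3.2.1]octan-6-ium tetrafluoroborate | C[C@@H]1CC[C@@H]2C[C@H]1[S@@+](Cc1ccc(OC)cc1)C2(C)C.F[B-](F)(F)F | intermediate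
18 | [(2R,3R)-3-(3,5-dimethoxyphenyl)-7-methoxy-2-(4-methoxyphenyl)-2,3-dihydro-1-benzofuran-5-yl]lithium | [Li]c1cc(OC)c2c(c1)[C@@H](c1cc(OC)cc(OC)c1)[C@H](c1ccc(OC)cc1)O2 | intermediate
19 | sodium 2-formyl-5-methoxy-3-[(4-methoxyphenyl)ethynyl]phenoxide | COc1ccc(C#Cc2cc(OC)cc([O-])c2C=O)cc1.[Na+] | intermediate
20 | ortho-hydroxybenzhydrol joining ring A and C5' (both carbinol epimers; 2'R,3'R) | COc1ccc(C#Cc2cc(OC)cc(O)c2C(O)c2cc(OC)c3c(c2)[C@@H](c2cc(OC)cc(OC)c2)[C@H](c2ccc(OC)cc2)O3)cc1 | intermediate
21 | p-tolyl sulfone of 20 (both epimers at the sulfonyl carbon; 2'R,3'R) | COc1ccc(C#Cc2cc(OC)cc(O)c2C(c2cc(OC)c3c(c2)[C@@H](c2cc(OC)cc(OC)c2)[C@H](c2ccc(OC)cc2)O3)S(=O)(=O)c2ccc(C)cc2)cc1 | intermediate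
22 | ortho-quinone methide: 6-(ring B arylmethylidene)-3-methoxy-5-[(4-methoxyphenyl)ethynyl]cyclohexa-2,4-dien-1-one (2'R,3'R) | COc1ccc(C#CC2=CC(OC)=CC(=O)C2=Cc2cc(OC)c3c(c2)[C@@H](c2cc(OC)cc(OC)c2)[C@H](c2ccc(OC)cc2)O3)cc1 | intermediate
23 | 4-methoxybenzylide of isothiocineole | C[C@@H]1CC[C@@H]2C[C@H]1[S@@+]([CH-]c1ccc(OC)cc1)C2(C)C | intermediate
24 | (2S,3S,2'R,3'R) heptamethyl ether with the C4 (4-methoxyphenyl)ethynyl arm | COc1ccc(C#Cc2cc(OC)cc3c2[C@H](c2cc(OC)c4c(c2)[C@@H](c2cc(OC)cc(OC)c2)[C@H](c2ccc(OC)cc2)O4)[C@@H](c2ccc(OC)cc2)O3)cc1 | intermediate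
25 | (2S,3S,2'R,3'R) heptaphenol with the C4 (4-hydroxyphenyl)ethynyl arm | Oc1ccc(C#Cc2cc(O)cc3c2[C@H](c2cc(O)c4c(c2)[C@@H](c2cc(O)cc(O)c2)[C@H](c2ccc(O)cc2)O4)[C@@H](c2ccc(O)cc2)O3)cc1 | intermediate
26 | CNP0172909.2, (2S,3S,2'R,3'R), Z | Oc1ccc(/C=C\c2cc(O)cc3c2[C@H](c2cc(O)c4c(c2)[C@@H](c2cc(O)cc(O)c2)[C@H](c2ccc(O)cc2)O4)[C@@H](c2ccc(O)cc2)O3)cc1 | target

**Step count**

Total step count: 15. Longest linear sequence: 10 (steps 1–5 and 11–15).

**Steps most likely to fail**

1. Step 5.
   - What may go wrong:
     - The bulky triarylethene may fit the confined pocket badly, so turnover slows and an unselective background takes over.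
     - Proton transfer may discriminate poorly between the alkene faces.
     - Reversible ring opening followed by loss of the C3' proton may erode the enantiomeric purity.
     - Cationic oligomerisation through the electron-rich aryl rings may compete.
   - Fallback (known enantioselective C–H insertion of donor/donor rhodium carbenes): it sets out from 5 and returns at 10. Alkylating the phenol of 5 with 6 (K2CO3, DMF, 60 °C) gives the 4-methoxybenzyl ether F1. Treatment with N2H4·H2O (EtOH, catalytic AcOH, reflux) gives the hydrazone F2. MnO2 in CH2Cl2 oxidises this to the diaryldiazomethane F3. With Rh2(R-PTAD)4 (1 mol %, antipode chosen for the C3' sense), F3 inserts into the benzylic O–CH2 bond and should give the cis-dihydrobenzofuran F4. Brief exposure to CF3CO2H in CH2Cl2 at 0 °C inverts C2' through the 4-methoxybenzyl cation and delivers trans 10.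

2. Step 13.
   - What may go wrong:
     - The hindered chiral benzylide may add slowly, so the quinone methide is consumed by self-reaction or by return of sulfinate.
     - The electron-rich sulfonium salt may lose its sulfide by ionisation before it is deprotonated.
     - Facial selectivity on the quinone methide may be poor.
   - Fallback (known racemic-type [4+1] annulation plus separation of diastereomers): it sets out from 21 and returns at 24. Compound 6, Me2S and NaBF4 in MeCN give (4-methoxybenzyl)dimethylsulfonium tetrafluoroborate F5. Cs2CO3 converts this in the flask into the small and reactive dimethylsulfonium 4-methoxybenzylide F6. Its annulation with 22 (generated from 21 as before) should give the two trans products. Because ring B is already a single enantiomer these are diastereomers. Compound 24 is separated by chromatography from the (2R,3R,2'R,3'R) diastereomer F7.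

3. Step 14.
   - What may go wrong:
     - Lewis acid ionisation of O1–C2 may be followed by capture of the cation by the neighbouring alkyne, or by loss of the C3 proton.
     - The alkyne may undergo bromoboration.
     - Cleavage of the seven ethers may be incomplete.
   - Fallback (demethylation before the alkyne is present, arm attached afterwards): it sets out from 10 and 12 and returns at 25.
     - Compound 12 with NaH gives sodium 3-bromo-2-formyl-5-methoxyphenoxide F8. Aryllithium 18 adds to it to give the bromo benzhydrol F9.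
     - p-TolSO2H gives the bromo sulfone F10. Cs2CO3 with 17 converts this, through the bromo ortho-quinone methide F11, into the C4-bromo hexamethyl ether F12.
     - BBr3 now acts on a substrate with no π-nucleophile next to C2 and should give the C4-bromo hexaphenol F13.
     - A copper-free Sonogashira coupling with 4-ethynylphenol (PdCl2(MeCN)2, XPhos, Cs2CO3, MeCN, 70 °C) then gives 25.

**Further compounds**

F1 | step 5 | [5-bromo-3-methoxy-2-(4-methoxybenzyloxy)phenyl](3,5-dimethoxyphenyl)methanone | COc1ccc(COc2c(OC)cc(Br)cc2C(=O)c2cc(OC)cc(OC)c2)cc1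
F2 | step 5 | hydrazone of F1 | COc1ccc(COc2c(OC)cc(Br)cc2C(=NN)c2cc(OC)cc(OC)c2)cc1
F3 | step 5 | diaryldiazomethane from F2 | COc1ccc(COc2c(OC)cc(Br)cc2C(=[N+]=[N-])c2cc(OC)cc(OC)c2)cc1
F4 | step 5 | (2S,3R)-5-bromo-3-(3,5-dimethoxyphenyl)-7-methoxy-2-(4-methoxyphenyl)-2,3-dihydro-1-benzofuran (cis) | Brc1cc(OC)c2c(c1)[C@@H](c1cc(OC)cc(OC)c1)[C@@H](c1ccc(OC)cc1)O2
F5 | step 13 | (4-methoxybenzyl)dimethylsulfonium tetrafluoroborate | C[S+](C)Cc1ccc(OC)cc1.F[B-](F)(F)F
F6 | step 13 | dimethylsulfonium 4-methoxybenzylide | C[S+](C)[CH-]c1ccc(OC)cc1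
F7 | step 13 | (2R,3R,2'R,3'R) diastereomer of 24 | COc1ccc(C#Cc2cc(OC)cc3c2[C@@H](c2cc(OC)c4c(c2)[C@@H](c2cc(OC)cc(OC)c2)[C@H](c2ccc(OC)cc2)O4)[C@H](c2ccc(OC)cc2)O3)cc1
F8 | step 14 | sodium 3-bromo-2-formyl-5-methoxyphenoxide | COc1cc([O-])c(C=O)c(Br)c1.[Na+]
F9 | step 14 | 3-bromo-2-{[(2R,3R)-ring B dihydrobenzofuran-5-yl](hydroxy)methyl}-5-methoxyphenol (both carbinol epimers) | COc1cc(O)c(C(O)c2cc(OC)c3c(c2)[C@@H](c2cc(OC)cc(OC)c2)[C@H](c2ccc(OC)cc2)O3)c(Br)c1
F10 | step 14 | p-tolyl sulfone of F9 (both epimers) | COc1cc(O)c(C(c2cc(OC)c3c(c2)[C@@H](c2cc(OC)cc(OC)c2)[C@H](c2ccc(OC)cc2)O3)S(=O)(=O)c2ccc(C)cc2)c(Br)c1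
F11 | step 14 | 5-bromo-3-methoxy-6-(ring B arylmethylidene)cyclohexa-2,4-dien-1-one | COC1=CC(=O)C(=Cc2cc(OC)c3c(c2)[C@@H](c2cc(OC)cc(OC)c2)[C@H](c2ccc(OC)cc2)O3)C(Br)=C1
F12 | step 14 | (2S,3S,2'R,3'R) C4-bromo hexamethyl ether | Brc1cc(OC)cc2c1[C@H](c1cc(OC)c3c(c1)[C@@H](c1cc(OC)cc(OC)c1)[C@H](c1ccc(OC)cc1)O3)[C@@H](c1ccc(OC)cc1)O2
F13 | step 14 | (2S,3S,2'R,3'R) C4-bromo hexaphenol | Brc1cc(O)cc2c1[C@H](c1cc(O)c3c(c1)[C@@H](c1cc(O)cc(O)c1)[C@H](c1ccc(O)cc1)O3)[C@@H](c1ccc(O)cc1)O2
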